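The number I began from was 45.4% of left-handed substrate at 40.0 min in the violet run, where the left-handed form had been half of the substrate charged. In these flasks a single-handed free catalyst turns left-handed substrate and partner into left-handed product, while a racemization catalyst interconverts the two substrates.

| flask | left-handed substrate | right-handed substrate | partner | free catalyst | racemization catalyst | temperature | remark | time |
|---|---|---|---|---|---|---|---|---|
| violet | 0.050 M | 0.050 M | 0.30 M | 0.20 mM | 2.3 mM | 55 °C | run made earlier |  |
| red | 0.20 M | 0.20 M | 0.30 M | 0.20 mM | 2.3 mM | 88 °C | run made earlier |  |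
| Tuesday's | 0.10 M | 0.10 M | 0.300 M | 0.20 mM | 2.3 mM | 40 °C |  | 2.5 h |
| Wednesday's | 0.10 M | 0.10 M | 0.300 M | 0.20 mM | 2.3 mM | 100 °C |  | 2.5 h |
| Friday's | 0.10 M | 0.10 M | 0.300 M | 0.20 mM | 2.3 mM | 70 °C |  | 2.5 h |

| run | time / min | left-handed product / % | left-handed substrate / % |
|---|---|---|---|
| violet | 2.50 | 0.2 | 50.0 |
| violet | 8.00 | 1.0 | 49.6 |
| violet | 12.0 | 2.6 | 48.3 |
| violet | 20.0 | 2.8 | 48.1 |
| violet | 25.0 | 2.8 | 47.3 |
| violet | 40.0 | 6.1 | 45.4 |
| red | 0.500 | 0.8 | 48.9 |
| red | 1.33 | 1.2 | 48.9 |
| red | 2.50 | 2.1 | 48.2 |
| red | 4.00 | 3.4 | 48.1 |
| red | 5.00 | 3.1 | 47.2 |
| red | 8.00 | 5.5 | 46.3 |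

(each reading ± 0.5 percentage points)

- which flask leads in amount of left-handed product, in percent of the left-handed substrate and right-handed substrate together charged ("all alike" within 1.5 percentage points) (Tuesday's / Wednesday's / Friday's / all alike)
- how much left-handed product is there at the end, in percent of the left-handed substrate and right-handed substrate together charged: Tuesday's
- how much left-handed product is there at the end, in percent of the left-handed substrate and right-handed substrate together charged: Wednesday's
- how much left-handed product is there at the end, in percent of the left-handed substrate and right-handed substrate together charged: Friday's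

- free catalyst is single-handed; left-handed substrate and right-handed substrate are mirror images of each other, charged as a racemate, each of them at the stated concentration

I reckoned with the fraction left, f, and not with the fraction made, and first took the main step by itself. With the same partner and free catalyst in both runs I assumed a step of first order in substrate, pseudo-first-order with k = −ln(f)/t, so that the different substrate charges dropped out:

violet, 55 °C: f = 0.908, k = 0.00241 min⁻¹

red, 88 °C: f = 0.926, k = 0.00961 min⁻¹

These are single readings with a scatter of 0.5 percentage points. Together they gave an activation energy of 41.3 kJ mol⁻¹, and from it the drain constant of the substrate at 70 °C, 0.00467 min⁻¹, which I carried on. For Friday's flask this gave f = 0.496, and with nothing refilling the left-handed substrate, 25.2% of left-handed product.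

Then I added racemization. At the last reading of the violet run the left-handed substrate had fallen by 4.6 points, less than the 6.1% of left-handed product read, so I took it to be refilled and treated both substrates as draining as one pool. Left-handed product took a share of the lost pool, a selectivity that I read as 0.703 on average over the last readings of the two runs, which raised my number for Friday's flask to 35.4%.

Last came the temperatures of the other flasks:

Tuesday's: 11.3%

Wednesday's: 62.8%

The red readings stop at 8.00 min, but Wednesday's flask runs 18.8 times as long and hotter, so I trusted its number least.

The forecast named Wednesday's, with 8%, 68% and 34% for Tuesday's, Wednesday's and Friday's, in its words “Wednesday's probably leads”, and my numbers differed somewhat from these.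

The flasks gave 9.04%, 8.32% and 25.6% in that order, and Friday's led.

    free catalyst → spent catalyst A (k = 6.40 × 10⁻⁴ s⁻¹, Ea = 105 kJ mol⁻¹)
    partner + free catalyst + right-handed substrate → free catalyst + right-handed product (k = 3.20 M⁻² s⁻¹, Ea = 41.0 kJ mol⁻¹)
    2 racemization catalyst → spent catalyst B (k = 0.0520 M⁻¹ s⁻¹, Ea = 76.0 kJ mol⁻¹)
    partner + free catalyst + left-handed substrate → free catalyst + left-handed product (k = 10.0 M⁻² s⁻¹, Ea = 47.0 kJ mol⁻¹)
    2 free catalyst ⇌ resting dimer, settled at all times (K = 59000 M⁻¹, ΔH = −1.00 kJ mol⁻¹)
    left-handed substrate + racemization catalyst ⇌ right-handed substrate + racemization catalyst, rate k6*[racemization catalyst]*[left-handed substrate] forward; the back reaction follows from the equilibrium constant (k = 4.60 M⁻¹ s⁻¹, Ea = 36.0 kJ mol⁻¹)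
    (constants at 70 °C)

Wednesday's 89% of left-handed substrate left is worth 7.48 min at the carried constant, out of 150 min. The activation energy of the conversion of free catalyst into spent catalyst A minus that of the step to left-handed product is 58.0 kJ mol⁻¹, and the first of these conversions speeds up by a factor of 650 from the coldest to the hottest flask. In Wednesday's flask spent catalyst A stood at 100% by 1.25 h, and left-handed product was 8.32% at 25.0 h. For Friday's recipe at 45 °C the carried constant gives 0.00150 min⁻¹, so 0.799 left and 14.1% of product; that flask computes to 84% left and 11.6%.

The earlier runs and the new flask stem from a simulated flask on assumed constants.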